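The target is made in the reaction phase and then either crosses into the second phase or is lost where it stands, and what follows reckons how that choice divides it.

    reagent in the reaction phase ⇌ reagent in the second phase, rate k1*([reagent in the reaction phase] - [reagent in the second phase]/K1) per volume of the first phase (K1 = 0.34, k1 = 0.085 s⁻¹)
    substrate + reagent in the reaction phase → target (k2 = 14 M⁻¹ s⁻¹)
    target ⇌ product in the second phase, rate k3*([target] - [product in the second phase]/K3) per volume of the first phase (K3 = 23, k3 = 0.069 s⁻¹)
    target → decomposed product (k4 = 0.070 s⁻¹)
    substrate + target → side product (k5 = 0.95 M⁻¹ s⁻¹)
    2 reagent in the reaction phase → homo dimer (k6 = 0.26 M⁻¹ s⁻¹)
    target → over-reaction product (k7 = 0.12 s⁻¹)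

substrate 0.071 M; reagent in the second phase 1.50 equiv; time 25 s; volume of the second phase over the first 1.0

- percent here means substrate units held: one side product counts as two
- what is said of target includes product in the second phase
- for a step with 2 of a species take k times the square, and two of it per event
- in the second phase: reagent in the second phase, product in the second phase; everything else is in the first
- charges count per volume of the first phase; a concentration in a rate is the amount of a species over the volume of its own phase; every rate counts per litre of the first phase
- run time (flask): 25 s

* how much target and product in the second phase together there is at 25 s, in percent of the substrate charged
* the change that raises the amount of target and product in the second phase together at 25 s, in percent of the substrate charged most ("none" if none brings more than 2 percentage points) (Saturday's / Sunday's / Monday's / none)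
* amount of target and product in the second phase together at 25 s, in percent of the substrate charged, after Sunday's

I climb the ladder of half-lives from the fastest rung to the slowest, with the two phases equal in volume:

reagent in the reaction phase, eaten by substrate at charged concentrations: 0.70 s
target leaving the first phase by crossing, decomposing and over-reacting, with total coefficient L = 0.069 s⁻¹ + 0.070 s⁻¹ + 0.12 s⁻¹ = 0.259 s⁻¹: 2.68 s
reagent leaking out of the second phase, at coefficient 0.250 s⁻¹: 2.77 s
target lost to side product at charged substrate: 10 s
the run: 25 s
product in the second phase returning: 231 s

At charged substrate the half-life of reagent in the reaction phase is shorter than that of the leak, but this comparison holds for the start of the flask and for nothing later. Target leaves the first phase in a time shorter than the run, and the return is slower than the run, so at the reading y is nearly what has crossed.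

The concentration that matters is the target's own: crossing, decomposing and over-reacting are each first order in it, so it cancels from their ratio, and substrate enters through the side step.

f = 0.069 s⁻¹ / L = 26.6 %

This f is the escape share, the part of first-phase target that crosses instead of being lost. My reckoning stops at a ceiling: y stands under f, and the side step takes some of the charge, at charged substrate at a pace slower than L. Saturday's and Sunday's leave f as it is, while Monday's lifts it:

f after Monday's = 42.1 %

So I name Monday's, with 16 percentage points on the ceiling.

The forecast goes further than my ceiling to a number: 23.7 % (range 22.7 % to 24.7 %), Monday's as the best change, and 24.5 % (range 23.5 % to 25.5 %) after Sunday's, reasoning that “Doubling the reagent halves the side loss”.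

The simulation gives 23.5 %, 24.1 % after Sunday's, and Monday's as best, with 13 points against 0.6 points for Sunday's and 0.2 points for Saturday's.

In this flask side product holds 10.9 % at the reading, and f of the remaining 89.1 % is 23.7 %. The neighbouring flask charges 0.28 M of substrate with the same equivalents and time. Since f contains no concentration, I carry it over unchanged. Side product in that flask holds 25.3 %, so f of the remainder is 19.9 %, and that flask gives 19.4 %.

The numbers belong to no real substance; what happens was integrated by code.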